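The diaryl ketone is disconnected at its carbonyl carbon, so that both bonds to this carbon are made at once from carbon monoxide. Ring A carbon C3 lies between the C2 and C4 oxygens, so lithiation between their acetal ethers places an iodine there. A palladium-catalysed carbonylative Suzuki coupling then joins C3, CO and ring B carbon C1' under basic conditions that leave the acid-sensitive isopropenyl groups alone. The precursor is the pentasubstituted ring A iodide that already carries the (R)-configured C10 side chain (stereocentre from the limonene chiral pool, attached by Negishi coupling), the C6 methoxy group and a free C5–H. C5 is alkenylated last.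

Key step: step 11

Ring A numbering used throughout: C1 side chain, C2 and C4 oxygens, C3 ketone carbon, C5 alkenyl, C6 methoxy.

Remark on the design: the ring B phenol is carried as a MOM ether like the two ring A phenols, because it is inert to Cs2CO3 at 80 °C and all three acetals then leave in one operation.

Assumption: (+)-limonene 1,2-oxide (the commercial cis/trans mixture made from (R)-(+)-limonene) and 3-(methoxymethoxy)phenylboronic acid are taken as purchasable.

Step 1
Reactants: 1 2,4,6-trihydroxybenzaldehyde
Product: 2 2-hydroxy-4,6-bis(methoxymethoxy)benzaldehyde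
Conditions: MOMCl (2.2 equiv), i-Pr2NEt (2.5 equiv), CH2Cl2, 0 °C to rt
Reagents that add atoms: chloromethyl methyl ether, COCCl
Why: Chloromethyl methyl ether alkylates the C4 hydroxyl and one ortho hydroxyl (Williamson-type acetal ether formation), while the second ortho hydroxyl stays free because it is held in a hydrogen bond to the aldehyde.

Step 2
Reactants: 2 2-hydroxy-4,6-bis(methoxymethoxy)benzaldehyde
Product: 3 2-methoxy-4,6-bis(methoxymethoxy)benzaldehyde
Conditions: MeI, K2CO3, DMF, 40 °C
Reagents that add atoms: iodomethane, CI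
Why: Williamson methylation of the remaining chelated phenol fixes the oxygen that becomes the C6 methoxy group of ring A.

Step 3
Reactants: 3 2-methoxy-4,6-bis(methoxymethoxy)benzaldehyde
Product: 5 2-methoxy-4,6-bis(methoxymethoxy)phenol, via aryl formate 4 (not isolated)
Conditions: mCPBA, CH2Cl2, 0 °C to rt; then K2CO3 (cat.), MeOH, rt
Reagents that add atoms: 3-chloroperoxybenzoic acid, OOC(=O)c1cccc(Cl)c1
Why: Dakin-type Baeyer–Villiger oxidation, in which the electron-rich aryl group migrates to oxygen to give the formate that is then transesterified by methanol, replaces the aldehyde by a hydroxyl without acid strong enough to touch the MOM ethers.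

Step 4
Reactants: 5 2-methoxy-4,6-bis(methoxymethoxy)phenol
Product: 6 2-methoxy-4,6-bis(methoxymethoxy)phenyl trifluoromethanesulfonate
Conditions: Tf2O, pyridine, CH2Cl2, −20 to 0 °C
Reagents that add atoms: trifluoromethanesulfonic anhydride, O=S(=O)(OS(=O)(=O)C(F)(F)F)C(F)(F)F
Why: O-Sulfonylation of the phenol gives the aryl triflate, the electrophile for the sp2–sp3 coupling at ring A carbon C1.

Step 5
Reactants: 7 (+)-limonene 1,2-oxide, (4R), cis/trans mixture at C1/C2
Product: 8 (3R)-6-oxo-3-(prop-1-en-2-yl)heptanal
Conditions: H5IO6 (1.2 equiv), THF/H2O, 0 °C to rt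
Reagents that add atoms: water, O
Why: Periodic acid hydrolyses either epoxide diastereomer to the 1,2-diol and cleaves it at once (glycol cleavage of the Malaprade type) to one keto aldehyde, leaving the isopropenyl group and the stereocenter, now C3 (R), untouched.

Step 6
Reactants: 8 (3R)-6-oxo-3-(prop-1-en-2-yl)heptanal
Product: 9 (3R)-6-oxo-3-(prop-1-en-2-yl)heptanoic acid
Conditions: NaClO2, NaH2PO4, 2-methyl-2-butene (excess), t-BuOH/H2O, 0 °C to rt
Reagents that add atoms: sodium chlorite (NaClO2), [Na+].[O-]Cl=O
Why: Pinnick oxidation converts the aldehyde into the acid without affecting the ketone or the 1,1-disubstituted alkene, the hypochlorous acid formed being taken up by 2-methyl-2-butene.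

Step 7
Reactants: 9 (3R)-6-oxo-3-(prop-1-en-2-yl)heptanoic acid
Product: 10 (3R)-6-methyl-3-(prop-1-en-2-yl)hept-6-enoic acid
Conditions: Ph3PCH3Br (2.5 equiv), KOtBu (3.5 equiv), THF, 0 °C to rt; mildly acidic work-up
Reagents that add atoms: methyltriphenylphosphonium bromide, C[P+](c1ccccc1)(c1ccccc1)c1ccccc1.[Br-]
Why: Wittig methylenation with an excess of the unstabilised ylide converts the ketone into the second 1,1-disubstituted alkene while the carboxylate is inert, and the stereocenter, which is not alpha to a carbonyl, cannot epimerise.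

Step 8
Reactants: 10 (3R)-6-methyl-3-(prop-1-en-2-yl)hept-6-enoic acid
Product: 12 (3S)-3-(iodomethyl)-2,6-dimethylhepta-1,6-diene, via Barton ester 11 (not isolated)
Conditions: 1-hydroxypyridine-2(1H)-thione, DCC, DMAP (cat.), CH2Cl2, 0 °C, dark; then CHI3 (3 equiv), tungsten lamp, rt
Reagents that add atoms: iodoform, IC(I)I; 1-hydroxypyridine-2(1H)-thione, S=c1ccccn1O (atoms of intermediate 11 only)
Why: Barton iododecarboxylation, a radical chain in which the thiohydroxamate ester loses CO2 and the primary radical takes iodine from iodoform much faster than it can add to either alkene, shortens the chain by one carbon; the stereocenter is beta to the radical and keeps its geometry (the descriptor becomes S only because CH2I outranks isopropenyl).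

Step 9
Reactants: 12 (3S)-3-(iodomethyl)-2,6-dimethylhepta-1,6-diene; 6 2-methoxy-4,6-bis(methoxymethoxy)phenyl trifluoromethanesulfonate
Product: 15 1-methoxy-3,5-bis(methoxymethoxy)-2-[(2R)-5-methyl-2-(prop-1-en-2-yl)hex-5-en-1-yl]benzene, via alkyllithium 13 (not isolated), via alkylzinc chloride 14 (not isolated)
Conditions: 12 (1.3 equiv), t-BuLi (2.1 equiv per 12), Et2O/pentane, −78 °C; ZnCl2 in THF, −78 to 0 °C; then 6, Pd(OAc)2 (5 mol %), SPhos (10 mol %), THF, 55 °C
Reagents that add atoms: tert-butyllithium, [Li]C(C)(C)C (lithium of 13 only); zinc chloride (ZnCl2), Cl[Zn]Cl (zinc and chlorine of 14 only)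
Why: Iodine–lithium exchange at −78 °C (too cold for the hexenyllithium to cyclise), transmetalation to zinc and Negishi coupling with a bulky biarylphosphine ligand, which accepts the two ortho oxygens of the triflate and suppresses beta-hydride elimination, should form the C1–CH2 bond without touching the stereocenter.

Step 10
Reactants: 15 1-methoxy-3,5-bis(methoxymethoxy)-2-[(2R)-5-methyl-2-(prop-1-en-2-yl)hex-5-en-1-yl]benzene
Product: 17 2-iodo-5-methoxy-1,3-bis(methoxymethoxy)-4-[(2R)-5-methyl-2-(prop-1-en-2-yl)hex-5-en-1-yl]benzene, via aryllithium 16 (not isolated)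
Conditions: n-BuLi (1.2 equiv), THF, 0 °C; then ICH2CH2I, −78 °C to rt
Reagents that add atoms: 1,2-diiodoethane, ICCI; n-butyllithium, [Li]CCCC (lithium of 16 only)
Why: Directed ortho-metalation removes C3–H, the only ring hydrogen flanked by two MOM ethers that can both chelate lithium (C5–H has one MOM ether and a methoxy group turned away by the C1 chain), and 1,2-diiodoethane iodinates the aryllithium without releasing free iodine toward the alkenes.

Step 11
Reactants: 17 2-iodo-5-methoxy-1,3-bis(methoxymethoxy)-4-[(2R)-5-methyl-2-(prop-1-en-2-yl)hex-5-en-1-yl]benzene; 18 carbon monoxide; 19 3-(methoxymethoxy)phenylboronic acid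
Product: 20 {4-methoxy-2,6-bis(methoxymethoxy)-3-[(2R)-5-methyl-2-(prop-1-en-2-yl)hex-5-en-1-yl]phenyl}[3-(methoxymethoxy)phenyl]methanone
Conditions: PdCl2(IPr)(3-chloropyridine) (5 mol %), Cs2CO3 (3 equiv), 19 (2 equiv), CO (1 atm, balloon), chlorobenzene, 80 °C
Reagents that add atoms: none
Why: Zerovalent palladium, formed from the carbene precatalyst, inserts into the C3–I bond; because both ortho positions carry MOM ethers, direct transmetalation at the arylpalladium is slow, CO inserts first to give the acylpalladium, and the boronate formed from 19 and Cs2CO3 then transmetalates before reductive elimination releases the ketone. The closest known reaction type is the carbonylative Suzuki–Miyaura coupling of di-ortho-substituted aryl iodides with carbene–palladium catalysts, which delivers hindered benzophenones. No ring is closed and no stereocenter is formed; the existing (R) centre is remote and not enolisable. The selectivity needed is ketone over direct biaryl and over reduction of the C–I bond, and it is secured by the di-ortho substitution at C3, the CO atmosphere and the bulky IPr ligand. The site is fixed by the iodine placed in step 10, and neither 1,1-disubstituted alkene can reach the acylpalladium in a small-ring geometry, so no carbopalladation competes. The medium is basic and free of Lewis acid, so the MOM ethers and isopropenyl groups should pass unchanged.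

Step 12
Reactants: 20 {4-methoxy-2,6-bis(methoxymethoxy)-3-[(2R)-5-methyl-2-(prop-1-en-2-yl)hex-5-en-1-yl]phenyl}[3-(methoxymethoxy)phenyl]methanone
Product: 21 {2,6-dihydroxy-4-methoxy-3-[(2R)-5-methyl-2-(prop-1-en-2-yl)hex-5-en-1-yl]phenyl}(3-hydroxyphenyl)methanone
Conditions: HCl (0.5 M) in MeOH/THF, rt to 40 °C, stopped at full conversion
Reagents that add atoms: none
Why: Acid-catalysed acetal exchange with methanol removes all three MOM groups as dimethoxymethane, and dilute HCl in methanol near room temperature is the setting in which prenyl-type alkenes next to phenols are routinely preserved.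

Step 13
Reactants: 21 {2,6-dihydroxy-4-methoxy-3-[(2R)-5-methyl-2-(prop-1-en-2-yl)hex-5-en-1-yl]phenyl}(3-hydroxyphenyl)methanone
Product: 22 {2,6-dihydroxy-3-iodo-4-methoxy-5-[(2R)-5-methyl-2-(prop-1-en-2-yl)hex-5-en-1-yl]phenyl}(3-hydroxyphenyl)methanone
Conditions: I2 (1.0 equiv, slow addition in THF), NaHCO3, THF/H2O, 0 °C
Reagents that add atoms: iodine, II
Why: Electrophilic aromatic iodination of the ring A phenolate at C5, its only free position, which is ortho to the C4 hydroxyl and the C6 methoxy group and para to the C2 hydroxyl, should be far faster than attack of one equivalent of iodine on ring B or on the alkenes.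

Step 14
Reactants: 22 {2,6-dihydroxy-3-iodo-4-methoxy-5-[(2R)-5-methyl-2-(prop-1-en-2-yl)hex-5-en-1-yl]phenyl}(3-hydroxyphenyl)methanone; 23 (E)-4,4,5,5-tetramethyl-2-(3-methylbut-1-en-1-yl)-1,3,2-dioxaborolane
Product: 24 (3-hydroxyphenyl){2,6-dihydroxy-4-methoxy-3-[(1E)-3-methylbut-1-en-1-yl]-5-[(2R)-5-methyl-2-(prop-1-en-2-yl)hex-5-en-1-yl]phenyl}methanone (CNP0208548.1)
Conditions: Pd(OAc)2 (5 mol %), SPhos (10 mol %), K3PO4 (5 equiv), 23 (1.5 equiv), THF/H2O, 50 °C
Reagents that add atoms: none
Why: Suzuki–Miyaura coupling transfers the alkenyl group with retention of its E geometry, SPhos supporting oxidative addition into the hindered, electron-rich C5–I bond and excess K3PO4 covering the three phenols, to give the target.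

Compound list
1 | 2,4,6-trihydroxybenzaldehyde | O=Cc1c(O)cc(O)cc1O | starting material
2 | 2-hydroxy-4,6-bis(methoxymethoxy)benzaldehyde | O=Cc1c(O)cc(OCOC)cc1OCOC | intermediate
3 | 2-methoxy-4,6-bis(methoxymethoxy)benzaldehyde | O=Cc1c(OC)cc(OCOC)cc1OCOC | intermediate
4 | 2-methoxy-4,6-bis(methoxymethoxy)phenyl formate (not isolated) | O=COc1c(OC)cc(OCOC)cc1OCOC | intermediate
5 | 2-methoxy-4,6-bis(methoxymethoxy)phenol | Oc1c(OC)cc(OCOC)cc1OCOC | intermediate
6 | 2-methoxy-4,6-bis(methoxymethoxy)phenyl trifluoromethanesulfonate | O=S(=O)(Oc1c(OC)cc(OCOC)cc1OCOC)C(F)(F)F | intermediate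
7 | (+)-limonene 1,2-oxide, (4R)-1-methyl-4-(prop-1-en-2-yl)-7-oxabicyclo[4.1.0]heptane, cis/trans mixture at C1/C2 | CC12OC1C[C@@H](CC2)C(C)=C | starting material
8 | (3R)-6-oxo-3-(prop-1-en-2-yl)heptanal | CC(=O)CC[C@H](CC=O)C(=C)C | intermediate
9 | (3R)-6-oxo-3-(prop-1-en-2-yl)heptanoic acid | CC(=O)CC[C@H](CC(=O)O)C(=C)C | intermediate
10 | (3R)-6-methyl-3-(prop-1-en-2-yl)hept-6-enoic acid | C=C(C)CC[C@H](CC(=O)O)C(=C)C | intermediate
11 | 2-thioxopyridin-1(2H)-yl (3R)-6-methyl-3-(prop-1-en-2-yl)hept-6-enoate (Barton ester, not isolated) | C=C(C)CC[C@H](CC(=O)On1ccccc1=S)C(=C)C | intermediate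
12 | (3S)-3-(iodomethyl)-2,6-dimethylhepta-1,6-diene | C=C(C)CC[C@H](CI)C(=C)C | intermediate
13 | [(2S)-5-methyl-2-(prop-1-en-2-yl)hex-5-en-1-yl]lithium (not isolated) | C=C(C)CC[C@H](C[Li])C(=C)C | intermediate
14 | chloro[(2S)-5-methyl-2-(prop-1-en-2-yl)hex-5-en-1-yl]zinc (not isolated) | C=C(C)CC[C@H](C[Zn]Cl)C(=C)C | intermediate
15 | 1-methoxy-3,5-bis(methoxymethoxy)-2-[(2R)-5-methyl-2-(prop-1-en-2-yl)hex-5-en-1-yl]benzene | C=C(C)CC[C@H](Cc1c(OCOC)cc(OCOC)cc1OC)C(=C)C | intermediate
16 | {4-methoxy-2,6-bis(methoxymethoxy)-3-[(2R)-5-methyl-2-(prop-1-en-2-yl)hex-5-en-1-yl]phenyl}lithium (not isolated) | C=C(C)CC[C@H](Cc1c(OCOC)c([Li])c(OCOC)cc1OC)C(=C)C | intermediate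
17 | 2-iodo-5-methoxy-1,3-bis(methoxymethoxy)-4-[(2R)-5-methyl-2-(prop-1-en-2-yl)hex-5-en-1-yl]benzene | C=C(C)CC[C@H](Cc1c(OCOC)c(I)c(OCOC)cc1OC)C(=C)C | intermediate
18 | carbon monoxide | [C-]#[O+] | starting material
19 | 3-(methoxymethoxy)phenylboronic acid | COCOc1cccc(B(O)O)c1 | starting material
20 | {4-methoxy-2,6-bis(methoxymethoxy)-3-[(2R)-5-methyl-2-(prop-1-en-2-yl)hex-5-en-1-yl]phenyl}[3-(methoxymethoxy)phenyl]methanone | C=C(C)CC[C@H](Cc1c(OCOC)c(C(=O)c2cccc(OCOC)c2)c(OCOC)cc1OC)C(=C)C | intermediate
21 | {2,6-dihydroxy-4-methoxy-3-[(2R)-5-methyl-2-(prop-1-en-2-yl)hex-5-en-1-yl]phenyl}(3-hydroxyphenyl)methanone | C=C(C)CC[C@H](Cc1c(O)c(C(=O)c2cccc(O)c2)c(O)cc1OC)C(=C)C | intermediate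
22 | {2,6-dihydroxy-3-iodo-4-methoxy-5-[(2R)-5-methyl-2-(prop-1-en-2-yl)hex-5-en-1-yl]phenyl}(3-hydroxyphenyl)methanone | C=C(C)CC[C@H](Cc1c(O)c(C(=O)c2cccc(O)c2)c(O)c(I)c1OC)C(=C)C | intermediate
23 | (E)-4,4,5,5-tetramethyl-2-(3-methylbut-1-en-1-yl)-1,3,2-dioxaborolane | CC(C)/C=C/B1OC(C)(C)C(C)(C)O1 | starting material
24 | (3-hydroxyphenyl){2,6-dihydroxy-4-methoxy-3-[(1E)-3-methylbut-1-en-1-yl]-5-[(2R)-5-methyl-2-(prop-1-en-2-yl)hex-5-en-1-yl]phenyl}methanone | C=C(C)CC[C@H](Cc1c(O)c(C(=O)c2cccc(O)c2)c(O)c(/C=C/C(C)C)c1OC)C(=C)C | target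

Total step count: 14.
Longest linear sequence: 10 steps (steps 1–4 and 9–14 from 1; the side-chain branch, steps 5–8 and 9–14 from 7, is equally long).

Steps most likely to fail

Step 11. The crowded C3 position may slow oxidative addition and transmetalation so much that direct coupling without CO uptake or reduction of the C–I bond takes over. The fallback sets out from 15 and comes back at 20. Compound 15 is lithiated as in step 10 to aryllithium 16, which is added at −78 °C in THF to commercial 3-(methoxymethoxy)benzaldehyde. This should give [3-(methoxymethoxy)phenyl]{4-methoxy-2,6-bis(methoxymethoxy)-3-[(2R)-5-methyl-2-(prop-1-en-2-yl)hex-5-en-1-yl]phenyl}methanol F1 as a mixture of carbinol epimers. Oxidation with Dess–Martin periodinane buffered with NaHCO3 in CH2Cl2 then gives ketone 20. Both operations are non-acidic and leave the alkenes and MOM ethers alone.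

Step 9. Oxidative addition into the electron-rich, di-ortho-oxygenated triflate may be sluggish, so that the alkylzinc is lost to protonation or beta-hydride pathways before it couples. The fallback sets out from 12 and comes back at 15. Iodide 12 is exchanged with t-BuLi as before, the alkyllithium is trapped with B(OMe)3 and the borate is treated with aqueous KHF2 to give the isolable potassium trifluoro[(2S)-5-methyl-2-(prop-1-en-2-yl)hex-5-en-1-yl]borate F2. This slow-release nucleophile tolerates the longer time and higher temperature that the triflate needs. It is coupled with 6 by Suzuki–Miyaura reaction (Pd(OAc)2, RuPhos, K2CO3, toluene/H2O, 80 °C) to give 15.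

Step 13. The iodonium formed reversibly at the isopropenyl group may be captured by the neighbouring C2 hydroxyl (iodoetherification) instead of the ring being substituted. The fallback sets out from 20 and comes back at 22. Ketone 20, in which no phenol is free, is iodinated at C5 with N-iodosuccinimide in MeCN at 0 °C to rt. This should give {3-iodo-4-methoxy-2,6-bis(methoxymethoxy)-5-[(2R)-5-methyl-2-(prop-1-en-2-yl)hex-5-en-1-yl]phenyl}[3-(methoxymethoxy)phenyl]methanone F3. Methanolysis with dilute HCl as in step 12 then removes the three MOM groups to give 22.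

Further compounds
F1 | step 11 | [3-(methoxymethoxy)phenyl]{4-methoxy-2,6-bis(methoxymethoxy)-3-[(2R)-5-methyl-2-(prop-1-en-2-yl)hex-5-en-1-yl]phenyl}methanol, both carbinol epimers | C=C(C)CC[C@H](Cc1c(OCOC)c(C(O)c2cccc(OCOC)c2)c(OCOC)cc1OC)C(=C)C
F2 | step 9 | potassium trifluoro[(2S)-5-methyl-2-(prop-1-en-2-yl)hex-5-en-1-yl]borate | C=C(C)CC[C@H](C[B-](F)(F)F)C(=C)C.[K+]
F3 | step 13 | {3-iodo-4-methoxy-2,6-bis(methoxymethoxy)-5-[(2R)-5-methyl-2-(prop-1-en-2-yl)hex-5-en-1-yl]phenyl}[3-(methoxymethoxy)phenyl]methanone | C=C(C)CC[C@H](Cc1c(OCOC)c(C(=O)c2cccc(OCOC)c2)c(OCOC)c(I)c1OC)C(=C)C
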